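**Plan**
- Cuts, in retrosynthetic order: the two bonds of the CH2 bridge (CH2–C6 of the trione ring B, then CH2–aryl carbon of ring A); the ring B bond between the enol carbon next to the quaternary centre and the butanoyl-bearing carbon; the chain bond between the other carbonyl on the quaternary centre and its CH2; finally prenyl–C, aryl–hexanoyl and O–CH3.
- Forward: ring A is bought as phloroglucinol, then acylated, 4-O-methylated and aminomethylated. For ring B a malonate unit carrying the quaternary centre is joined to heptane-2,4-dione to give a linear 3,5,7-triketo ester, which one Claisen condensation folds into the carbocycle. The rings are joined last through an ortho-quinone methide.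
- Enabling feature: in the chain the ester carbon C1 and the ketone carbons C3, C5, C7 alternate with C2, C4, C6. The doubly activated C6 methylene therefore stands 1,5 to C1 and can close only the six-membered ring B. The fully substituted C2 (CH3, prenyl) has no hydrogen, cannot lead to an aromatic pyranone and favours the folded conformer.
- Stereochemistry: the single (R) quaternary centre comes from carboxylesterase desymmetrization of a prochiral malonate. It is never enolizable, and the chemical difference between its two carbonyl groups (acyl imidazole versus methyl ester) decides which one becomes which side of ring B.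

Key step: step 4

Assumption: the carboxylesterase (crude pig liver enzyme or a recombinant isoenzyme picked in a small screen) is taken to hydrolyse the pro-S ester group of the prenylated malonate, which gives the (R)-half-ester; the route is written for that outcome.

Step 1
Reactants: 1 dimethyl 2-methylmalonate; 2 1-bromo-3-methylbut-2-ene (prenyl bromide)
Product: 3 dimethyl 2-methyl-2-(3-methylbut-2-en-1-yl)malonate
Conditions: NaH (1.1 equiv), THF, 0 °C; then 2, 0 °C to rt
Reagents that add atoms: none
Why: C-alkylation of the malonate enolate (SN2 at the primary allylic carbon of 2) should give the prochiral quaternary diester, and over-alkylation is impossible because no acidic hydrogen remains.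

Step 2
Reactants: 3 dimethyl 2-methyl-2-(3-methylbut-2-en-1-yl)malonate
Product: 4 (R)-2-(methoxycarbonyl)-2,5-dimethylhex-4-enoic acid
Conditions: pig liver esterase (carboxylesterase), 0.1 M phosphate buffer pH 7.5, DMSO (10 vol%), pH-stat with 1 M NaOH, 25 °C; then HCl to pH 2
Reagents that add atoms: water, O
Why: Enzymatic desymmetrization by ester hydrolysis: the carboxylesterase places the methyl and prenyl groups in pockets of different size and so should hydrolyse only one of the two enantiotopic ester groups (taken as pro-S), which sets the quaternary stereocentre as (R), and the reaction stops at the half-ester because the carboxylate is not a substrate.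

Step 3
Reactants: 4 (R)-2-(methoxycarbonyl)-2,5-dimethylhex-4-enoic acid; 5 heptane-2,4-dione
Product: 8 methyl (R)-2-methyl-2-(3-methylbut-2-en-1-yl)-3,5,7-trioxodecanoate, via acyl imidazolide 6 (not isolated), via dilithium dienolate 7 (not isolated)
Conditions: 4, 1,1'-carbonyldiimidazole (1.05 equiv), THF, rt to 40 °C; separately 5 (3 equiv), LiN(iPr)2 (6 equiv), THF, −78 to 0 °C; add 6 to 7 at −78 °C, warm to −30 °C; cold 1 M HCl
Reagents that add atoms: none
Why: Terminal C-acylation of a 1,3-diketone dianion (Claisen-type acylation): the carbanion of 7 formed kinetically at the methyl end should attack only the acyl imidazole carbonyl of 6, which is far more electrophilic than the neopentyl-like methyl ester, so the two carbonyl groups on the stereocentre stay differentiated and the configuration is untouched.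

Step 4
Reactants: 8 methyl (R)-2-methyl-2-(3-methylbut-2-en-1-yl)-3,5,7-trioxodecanoate
Product: 9 (R)-2-butanoyl-3,5-dihydroxy-4-methyl-4-(3-methylbut-2-en-1-yl)cyclohexa-2,5-dien-1-one
Conditions: NaOMe (3 equiv), MeOH, 0 °C to 40 °C; then cold 1 M HCl
Reagents that add atoms: none
Why: NaOMe converts the triketone into its enolates, the C6 carbanion (between the C5 and C7 carbonyls) adds to the ester carbon C1, methoxide leaves, and the 2-acyl-1,3,5-trione formed is deprotonated at once, which makes the closure irreversible. The closest known reaction type is the intramolecular Claisen (Dieckmann) condensation by which 3,5,7-triketo esters give acylphloroglucinols and 2,2-disubstituted 3,5-diketo esters give 4,4-disubstituted cyclohexane-1,3,5-triones, the laboratory form of the C6-to-C1 folding of a tetraketide. Ring B closes in the 6-(enolexo)-exo-trig mode. No stereocentre is made: C2 has no hydrogen and takes no part in the bond changes, so its (R) configuration passes into the ring, and the direction of the chain places the butanoyl group only on the carbon next to the former ester carbon. The step needs C- instead of O-acylation and attack by C6 alone: C4 could close only a four-membered and C8 only an eight-membered ring, and the enol lactone from O-attack cannot tautomerize to an aromatic 4-hydroxypyranone because C2 is quaternary, so it stays an acyl donor that methoxide reopens until the trione enolate, the thermodynamic sink, is reached. Ester exchange with methoxide is degenerate, and the C3 carbonyl is shielded from retro-Claisen cleavage because it is part of an enolate and flanked by the quaternary carbon.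

Step 5
Reactants: 10 benzene-1,3,5-triol (phloroglucinol); 11 hexanoyl chloride
Product: 12 1-(2,4,6-trihydroxyphenyl)hexan-1-one
Conditions: AlCl3 (3.5 equiv), PhNO2, rt to 60 °C; then ice and 1 M HCl
Reagents that add atoms: none
Why: Friedel–Crafts C-acylation of the electron-rich triol should stop after one acyl group because the chelated ketone deactivates the ring.

Step 6
Reactants: 12 1-(2,4,6-trihydroxyphenyl)hexan-1-one
Product: 13 1-(2,6-dihydroxy-4-methoxyphenyl)hexan-1-one
Conditions: Me2SO4 (1.0 equiv), K2CO3 (1.0 equiv), acetone, rt
Reagents that add atoms: dimethyl sulfate, COS(=O)(=O)OC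
Why: O-methylation (Williamson type) with limiting reagent: the 4-hydroxyl is the most acidic and the only one not held in a hydrogen bond to the ketone, so it should be methylated first.

Step 7
Reactants: 13 1-(2,6-dihydroxy-4-methoxyphenyl)hexan-1-one
Product: 14 1-{3-[(dimethylamino)methyl]-2,6-dihydroxy-4-methoxyphenyl}hexan-1-one
Conditions: CH2(NMe2)2 (1.0 equiv), 1,4-dioxane, rt; used without chromatography
Reagents that add atoms: bis(dimethylamino)methane, CN(C)CN(C)C
Why: Phenol Mannich reaction with a preformed aminal: the acidic phenol ionizes the aminal to the methyleneiminium ion, which should attack one of the two equivalent free ring positions (between OH and OCH3), and one equivalent of reagent limits double aminomethylation.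

Step 8
Reactants: 9 (R)-2-butanoyl-3,5-dihydroxy-4-methyl-4-(3-methylbut-2-en-1-yl)cyclohexa-2,5-dien-1-one; 14 1-{3-[(dimethylamino)methyl]-2,6-dihydroxy-4-methoxyphenyl}hexan-1-one
Product: 15 elaphopilosin B
Conditions: 14 (1.1 equiv), 1,4-dioxane, 90 °C, slow N2 stream
Reagents that add atoms: none
Why: Ortho-quinone methide alkylation (Michael type): proton transfer from the acidic trione 9 to the amine of 14 and loss of dimethylamine should unmask the quinone methide, which is captured by the only nucleophilic carbon of 9 (C6 of ring B), and rearomatization gives the methylene bridge without touching the remote quaternary stereocentre.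

**Compound list**
1 | dimethyl 2-methylmalonate | COC(=O)C(C)C(=O)OC | starting material
2 | 1-bromo-3-methylbut-2-ene (prenyl bromide) | CC(C)=CCBr | starting material
3 | dimethyl 2-methyl-2-(3-methylbut-2-en-1-yl)malonate | COC(=O)C(C)(CC=C(C)C)C(=O)OC | intermediate
4 | (R)-2-(methoxycarbonyl)-2,5-dimethylhex-4-enoic acid | OC(=O)[C@@](C)(CC=C(C)C)C(=O)OC | intermediate
5 | heptane-2,4-dione | CCCC(=O)CC(C)=O | starting material
6 | methyl (R)-2-(1H-imidazole-1-carbonyl)-2,5-dimethylhex-4-enoate (acyl imidazolide) | COC(=O)[C@](C)(CC=C(C)C)C(=O)n1ccnc1 | intermediate
7 | dilithium hepta-1,3-diene-2,4-diolate (dilithium dienolate of 5) | [Li+].[Li+].C=C([O-])C=C([O-])CCC | intermediate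
8 | methyl (R)-2-methyl-2-(3-methylbut-2-en-1-yl)-3,5,7-trioxodecanoate | COC(=O)[C@](C)(CC=C(C)C)C(=O)CC(=O)CC(=O)CCC | intermediate
9 | (R)-2-butanoyl-3,5-dihydroxy-4-methyl-4-(3-methylbut-2-en-1-yl)cyclohexa-2,5-dien-1-one | O=C1C=C(O)[C@@](C)(CC=C(C)C)C(O)=C1C(=O)CCC | intermediate
10 | benzene-1,3,5-triol (phloroglucinol) | Oc1cc(O)cc(O)c1 | starting material
11 | hexanoyl chloride | CCCCCC(=O)Cl | starting material
12 | 1-(2,4,6-trihydroxyphenyl)hexan-1-one | CCCCCC(=O)c1c(O)cc(O)cc1O | intermediate
13 | 1-(2,6-dihydroxy-4-methoxyphenyl)hexan-1-one | CCCCCC(=O)c1c(O)cc(OC)cc1O | intermediate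
14 | 1-{3-[(dimethylamino)methyl]-2,6-dihydroxy-4-methoxyphenyl}hexan-1-one | CCCCCC(=O)c1c(O)cc(OC)c(CN(C)C)c1O | intermediate
15 | elaphopilosin B, (R)-2-butanoyl-6-[(3-hexanoyl-2,4-dihydroxy-6-methoxyphenyl)methyl]-3,5-dihydroxy-4-methyl-4-(3-methylbut-2-en-1-yl)cyclohexa-2,5-dien-1-one | CCCCCC(=O)c1c(O)cc(OC)c(CC2=C(O)[C@@](C)(CC=C(C)C)C(O)=C(C(=O)CCC)C2=O)c1O | target

Total step count: 8. Longest linear sequence: 5 steps (steps 1, 2, 3, 4, 8).

**Steps most likely to fail**

Step 4. The chain may acylate on oxygen and rest as the enol lactone, may be cleaved by retro-Claisen attack of methoxide at the C7 or C3 carbonyl, or may close too slowly onto the hindered ester. The fallback sets out from 2 and comes back at 9; it gives up the chain folding for dearomatizing alkylation followed by resolution. Friedel–Crafts acylation of commercial 2-methylbenzene-1,3,5-triol (Cc1c(O)cc(O)cc1O) with butanoyl chloride (CCCC(=O)Cl) and AlCl3 in PhNO2 should give 1-(2,4,6-trihydroxy-3-methylphenyl)butan-1-one F3. C-alkylation of its sodium phenolate with 2 (NaOMe, MeOH, 0 °C) at the methyl-bearing ring carbon should dearomatize the ring. After separation from the aromatic isomer prenylated at the free ring carbon, this gives racemic 2-butanoyl-3,5-dihydroxy-4-methyl-4-(3-methylbut-2-en-1-yl)cyclohexa-2,5-dien-1-one F4. Preparative HPLC on a chiral stationary phase then delivers 9, whose configuration is to be assigned by circular dichroism.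

Step 2. The enzyme may discriminate the two enantiotopic ester groups poorly or in the opposite sense. The fallback sets out from 3 and comes back at 4; it replaces desymmetrization by classical resolution. Half-saponification of 3 (KOH, 1 equiv, MeOH/H2O, rt; then HCl) should give racemic 2-(methoxycarbonyl)-2,5-dimethylhex-4-enoic acid F1. Fractional crystallization with 1-phenylethylamine (CC(N)c1ccccc1; the enantiomer that deposits the wanted acid, chosen by trial) should give the salt 1-phenylethylammonium (R)-2-(methoxycarbonyl)-2,5-dimethylhex-4-enoate F2. Acidification returns 4.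

Step 8. The methylene unit may be exchanged between the partners by retro-Michael cleavage, which leads to symmetrical dimers, and the aromatic ring may be alkylated a second time at its remaining free position. The fallback sets out from 13 and comes back at 15; it fixes the one-carbon unit on ring A as a non-transferable aldehyde. Vilsmeier–Haack formylation of 13 (POCl3, DMF, EtOAc, 0 °C to rt; aqueous hydrolysis) should give 3-hexanoyl-2,4-dihydroxy-6-methoxybenzaldehyde F5. Reductive Knoevenagel alkylation of 9 with F5 (L-proline cat., Hantzsch ester, CH2Cl2/EtOH, rt) should form the arylidene trione and reduce it in the same flask to the CH2 bridge of 15.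

**Further compounds**
F1 | step 2 | racemic 2-(methoxycarbonyl)-2,5-dimethylhex-4-enoic acid | COC(=O)C(C)(CC=C(C)C)C(O)=O
F2 | step 2 | 1-phenylethylammonium (R)-2-(methoxycarbonyl)-2,5-dimethylhex-4-enoate (the structures do not show the hand of the amine) | CC([NH3+])c1ccccc1.[O-]C(=O)[C@@](C)(CC=C(C)C)C(=O)OC
F3 | step 4 | 1-(2,4,6-trihydroxy-3-methylphenyl)butan-1-one | CCCC(=O)c1c(O)cc(O)c(C)c1O
F4 | step 4 | racemic 2-butanoyl-3,5-dihydroxy-4-methyl-4-(3-methylbut-2-en-1-yl)cyclohexa-2,5-dien-1-one | CCCC(=O)C1=C(O)C(C)(CC=C(C)C)C(O)=CC1=O
F5 | step 8 | 3-hexanoyl-2,4-dihydroxy-6-methoxybenzaldehyde | CCCCCC(=O)c1c(O)cc(OC)c(C=O)c1O
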